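## Retrosynthetic overview

1. C16–C17: the E,E,E-triene is closed last. An alkyne-terminated core is hydroborated and Suzuki-coupled with (1E,3E)-1-iodohexa-1,3-diene, so no oxidisable polyene is present during the peroxide chemistry.
2. C6–CH3: the tertiary peroxide centre comes from axial methyl delivery to a bicyclic peroxycarbenium ion made from a C6 methoxy peroxyketal. C6 is therefore relayed from C3/C4 and does not depend on a methyl-versus-alkyl choice.
3. Key operation (both rings, one flask): an acyclic (E)-γ-hydroxy enoate bearing a 1,1-disubstituted alkene is treated with O3/MeOH, then catalytic base. This forms C6–OO (carbonyl oxide capture), then C3–O (ring 1, the 1,2-dioxane, by 6-exo peroxy-Michael), then O–C1 (ring 2, the cis-fused γ-lactone).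
4. C4–C5: catalytic asymmetric 2-alkylallylboration of methyl (E)-4-oxopent-2-enoate sets C4, the only reagent-controlled stereocentre.
5. The allylboronate is made in two steps from methyl undec-10-ynoate (ester → allylsilane → allylboronate).

Atom labels C1–C22 in the text follow the chain: C1 lactone C=O, C2 CH2, C3 CH–OO, C4 C(Me)–O, C5 CH2, C6 C(Me)–OO, C7–C22 side chain. Systematic names use von Baeyer numbering, in which position 1 = C3, position 4 = C6 and position 6 = C4.

Assumption: (S)-3,3′-Br2-BINOL is taken as the catalyst enantiomer that sends the allyl group to the Si face of ketone 9; if the sense is the reverse, the equally available (R)-catalyst is used and nothing else changes.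

## Route

Step 1
Reactants: 1 methyl undec-10-ynoate; 2 (trimethylsilyl)methylmagnesium chloride
Product: 4 trimethyl(2-methylidenedodec-11-yn-1-yl)silane, via bis-silyl carbinol 3 (not isolated)
Conditions: 2 (5 equiv), anhydrous CeCl3 (5 equiv), THF, −78 °C → rt; aq. work-up; then SiO2, CH2Cl2, rt
Reagents that add atoms: (trimethylsilyl)methylmagnesium chloride, C[Si](C)(C)C[Mg]Cl
Why: CeCl3-activated double Grignard addition to the ester followed by Peterson elimination of one β-silyl group gives the 2-substituted allylsilane in one flask, any acetylide formed is reprotonated on quench, and no stereocentre is made.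

Step 2
Reactants: 4 trimethyl(2-methylidenedodec-11-yn-1-yl)silane; 5 boron trichloride; 6 2,2-dimethylpropane-1,3-diol
Product: 8 5,5-dimethyl-2-(2-methylidenedodec-11-yn-1-yl)-1,3,2-dioxaborinane, via allyldichloroborane 7 (not isolated)
Conditions: BCl3 (1.0 equiv, 1 M in CH2Cl2), CH2Cl2, −78 → −20 °C; then 6 (1.0 equiv), Et3N (2.1 equiv), −78 °C → rt; filter, concentrate
Reagents that add atoms: boron trichloride, ClB(Cl)Cl; 2,2-dimethylpropane-1,3-diol, OCC(C)(C)CO
Why: SE2′ borodesilylation (the allyl transposition is degenerate here) is much faster at low temperature than chloroboration of the remote alkyne, and the dichloroborane is capped as a glycol ester that can still exchange with a chiral diol in step 3.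

Step 3
Reactants: 8 5,5-dimethyl-2-(2-methylidenedodec-11-yn-1-yl)-1,3,2-dioxaborinane; 9 methyl (2E)-4-oxopent-2-enoate
Product: 11 methyl (2E,4S)-4-hydroxy-4-methyl-6-methylidenehexadec-2-en-15-ynoate, via borate ester 10 (not isolated)
Conditions: (S)-3,3′-Br2-BINOL (10 mol %), t-BuOH (2 equiv), toluene, rt, 24–48 h; aq. work-up
Reagents that add atoms: methyl (2E)-4-oxopent-2-enoate, COC(=O)/C=C/C(C)=O
Why: Chiral-diol-catalysed asymmetric allylboration of a ketone adds strictly 1,2 through a closed chair transition state with the alkenyl arm equatorial and the methyl axial, so allyl reaches the Si face and C4 is set as S, while the E-enoate cannot lactonise prematurely.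

Step 4
Reactants: 11 methyl (2E,4S)-4-hydroxy-4-methyl-6-methylidenehexadec-2-en-15-ynoate; 12 ozone; 13 methanol
Product: 17 (1S,6S)-4-(dec-9-yn-1-yl)-4-methoxy-6-methyl-2,3,7-trioxabicyclo[4.3.0]nonan-8-one (both C6 ketal epimers), via carbonyl oxide 14 (not isolated), via hydroperoxyketal 15 (not isolated), via dioxane hydroxy ester 16 (not isolated)
Conditions: O3, CH2Cl2–MeOH (4:1), −78 °C, Sudan Red 7B end point; N2 purge; then Cs2CO3 (0.2 equiv), −78 °C → rt, 12 h
Reagents that add atoms: ozone, [O-][O+]=O; methanol, CO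
Why: Criegee ozonolysis attacks only the electron-rich 1,1-disubstituted alkene (enoate and alkyne react far more slowly), methanol captures the more substituted carbonyl oxide, and under catalytic base in protic medium a reversible 6-exo peroxy-Michael addition closes the dioxane, after which only the C3 epimer with its acetate arm cis to the C4 hydroxyl can lactonise, so the equilibrium drains to the cis-fused (3S,4S) bicycle.

Step 5
Reactants: 17 (1S,6S)-4-(dec-9-yn-1-yl)-4-methoxy-6-methyl-2,3,7-trioxabicyclo[4.3.0]nonan-8-one; 18 trimethylaluminium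
Product: 20 (1S,4S,6S)-4-(dec-9-yn-1-yl)-4,6-dimethyl-2,3,7-trioxabicyclo[4.3.0]nonan-8-one, via peroxycarbenium ion 19 (not isolated)
Conditions: AlMe3 (3 equiv), Me3SiOTf (10 mol %), CH2Cl2, −78 → −30 °C; aq. potassium sodium tartrate
Reagents that add atoms: trimethylaluminium, C[Al](C)C
Why: Proposed new method: Lewis-acid ionisation of the exocyclic methoxy group converts both ketal epimers into the same peroxycarbenium ion 19, whose favoured half-chair holds the C4 acyloxy oxygen pseudoaxial and the C4 methyl and C3 arm pseudoequatorial, so methyl is delivered along the axial trajectory cis to the lactone oxygen (the other face would build a 1,3-diaxial Me/Me contact) and C6 is set as S with the long chain equatorial; the closest known reaction types are Lewis-acid substitution of monoperoxyketals by allylsilanes through peroxycarbenium ions and AlMe3 methylation of anomeric centres in peroxide-containing trioxanes.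

Step 6
Reactants: 21 (2E)-pent-2-enal; 22 iodoform
Product: 23 (1E,3E)-1-iodohexa-1,3-diene
Conditions: CrCl2 (6 equiv), CHI3 (2 equiv), THF–dioxane (1:6), 0 °C, dark
Reagents that add atoms: iodoform, IC(I)I
Why: Takai olefination converts the enal into the E-vinyl iodide with one-carbon homologation and leaves the existing E-alkene untouched.

Step 7
Reactants: 20 (1S,4S,6S)-4-(dec-9-yn-1-yl)-4,6-dimethyl-2,3,7-trioxabicyclo[4.3.0]nonan-8-one; 24 dicyclohexylborane; 23 (1E,3E)-1-iodohexa-1,3-diene
Product: 26 (1S,4S,6S)-4-[(9E,11E,13E)-hexadeca-9,11,13-trien-1-yl]-4,6-dimethyl-2,3,7-trioxabicyclo[4.3.0]nonan-8-one (target), via alkenylborane 25 (not isolated)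
Conditions: pre-formed Cy2BH (1.05 equiv), THF, 0 °C, 1 h; then 23 (1.2 equiv), Pd(PPh3)4 (5 mol %), degassed aq. K3PO4 (2 equiv), THF, rt, dark
Reagents that add atoms: (1E,3E)-1-iodohexa-1,3-diene, CC/C=C/C=C/I
Why: Syn hydroboration of the terminal alkyne is much faster than any reaction of the lactone or the hindered dialkyl peroxide and gives the E-alkenylborane, and Suzuki–Miyaura coupling with retention at both sp2 carbons gives the all-E triene at room temperature, conditions under which 1,2-dioxanes tolerate zerovalent palladium, and no stereocentre is touched.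

## Compound list

1 | methyl undec-10-ynoate | C#CCCCCCCCCC(=O)OC | starting material
2 | (trimethylsilyl)methylmagnesium chloride | C[Si](C)(C)C[Mg]Cl | starting material
3 | 1-(trimethylsilyl)-2-[(trimethylsilyl)methyl]dodec-11-yn-2-ol | C#CCCCCCCCCC(O)(C[Si](C)(C)C)C[Si](C)(C)C | intermediate (not isolated)
4 | trimethyl(2-methylidenedodec-11-yn-1-yl)silane | C#CCCCCCCCCC(=C)C[Si](C)(C)C | intermediate
5 | boron trichloride | ClB(Cl)Cl | starting material
6 | 2,2-dimethylpropane-1,3-diol | OCC(C)(C)CO | starting material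
7 | dichloro(2-methylidenedodec-11-yn-1-yl)borane | C#CCCCCCCCCC(=C)CB(Cl)Cl | intermediate (not isolated)
8 | 5,5-dimethyl-2-(2-methylidenedodec-11-yn-1-yl)-1,3,2-dioxaborinane | C#CCCCCCCCCC(=C)CB1OCC(C)(C)CO1 | intermediate
9 | methyl (2E)-4-oxopent-2-enoate | COC(=O)/C=C/C(C)=O | starting material
10 | methyl (2E,4S)-4-[(5,5-dimethyl-1,3,2-dioxaborinan-2-yl)oxy]-4-methyl-6-methylidenehexadec-2-en-15-ynoate | COC(=O)/C=C/[C@@](C)(OB1OCC(C)(C)CO1)CC(=C)CCCCCCCCC#C | intermediate (not isolated)
11 | methyl (2E,4S)-4-hydroxy-4-methyl-6-methylidenehexadec-2-en-15-ynoate | COC(=O)/C=C/[C@@](C)(O)CC(=C)CCCCCCCCC#C | intermediate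
12 | ozone | [O-][O+]=O | starting material
13 | methanol | CO | starting material
14 | C6 carbonyl oxide of methyl (2E,4S)-4-hydroxy-4-methyl-6-oxohexadec-2-en-15-ynoate | COC(=O)/C=C/[C@@](C)(O)CC(=[O+][O-])CCCCCCCCC#C | intermediate (not isolated)
15 | methyl (2E,4S)-6-hydroperoxy-4-hydroxy-6-methoxy-4-methylhexadec-2-en-15-ynoate (C6 epimers) | COC(=O)/C=C/[C@@](C)(O)CC(OC)(OO)CCCCCCCCC#C | intermediate (not isolated)
16 | methyl 2-[(3S,4S)-6-(dec-9-yn-1-yl)-4-hydroxy-6-methoxy-4-methyl-1,2-dioxan-3-yl]acetate (C6 epimers) | COC(=O)C[C@@H]1OOC(OC)(CCCCCCCCC#C)C[C@]1(C)O | intermediate (not isolated)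
17 | (1S,6S)-4-(dec-9-yn-1-yl)-4-methoxy-6-methyl-2,3,7-trioxabicyclo[4.3.0]nonan-8-one (C6 ketal epimers) | C#CCCCCCCCCC1(OC)C[C@]2(C)OC(=O)C[C@@H]2OO1 | intermediate
18 | trimethylaluminium | C[Al](C)C | starting material
19 | (1S,6S)-4-(dec-9-yn-1-yl)-6-methyl-8-oxo-2,3,7-trioxabicyclo[4.3.0]non-3-en-3-ium (peroxycarbenium ion) | C#CCCCCCCCCC1=[O+]O[C@H]2CC(=O)O[C@@]2(C)C1 | intermediate (not isolated)
20 | (1S,4S,6S)-4-(dec-9-yn-1-yl)-4,6-dimethyl-2,3,7-trioxabicyclo[4.3.0]nonan-8-one | C#CCCCCCCCC[C@@]1(C)C[C@]2(C)OC(=O)C[C@@H]2OO1 | intermediate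
21 | (2E)-pent-2-enal | CC/C=C/C=O | starting material
22 | iodoform | IC(I)I | starting material
23 | (1E,3E)-1-iodohexa-1,3-diene | CC/C=C/C=C/I | intermediate
24 | dicyclohexylborane | C1CCC(CC1)BC1CCCCC1 | starting material
25 | (1S,4S,6S)-4-[(9E)-10-(dicyclohexylboranyl)dec-9-en-1-yl]-4,6-dimethyl-2,3,7-trioxabicyclo[4.3.0]nonan-8-one | C1CCC(CC1)B(/C=C/CCCCCCCC[C@@]2(C)C[C@]3(C)OC(=O)C[C@@H]3OO2)C4CCCCC4 | intermediate (not isolated)
26 | (1S,4S,6S)-4-[(9E,11E,13E)-hexadeca-9,11,13-trien-1-yl]-4,6-dimethyl-2,3,7-trioxabicyclo[4.3.0]nonan-8-one | CC/C=C/C=C/C=C/CCCCCCCC[C@@]1(C)C[C@]2(C)OC(=O)C[C@@H]2OO1 | target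

## Step count and risks

Total step count: 7. Longest linear sequence: 6 (steps 1, 2, 3, 4, 5, 7). No protecting groups are used.

**Step 5 is the most likely to fail.**
- The peroxycarbenium ion may lose a proton to give an enol peroxide.
- The Lewis acid may cleave the O–O bond.
- Each ketal epimer may be methylated with retention inside a tight ion pair, which would erode the C6 ratio.

The fallback sets out from 11 and gives up the ketal detour. Mukaiyama–Isayama peroxysilylation (Co(thd)2 with thd = 2,2,6,6-tetramethylheptane-3,5-dionate, O2, Et3SiH, 1,2-dichloroethane, rt) of the 1,1-disubstituted alkene gives methyl (2E,4S)-4-hydroxy-4,6-dimethyl-6-[(triethylsilyl)peroxy]hexadec-2-en-15-ynoate F1 as a roughly 1:1 pair of C6 epimers. Bu4NF in THF then frees methyl (2E,4S)-6-hydroperoxy-4-hydroxy-4,6-dimethylhexadec-2-en-15-ynoate F2. This closes in the same flask through methyl 2-[(3S,4S)-6-(dec-9-yn-1-yl)-4-hydroxy-4,6-dimethyl-1,2-dioxan-3-yl]acetate F3, again forming both rings in one operation. The products are 20 and (1S,4R,6S)-4-(dec-9-yn-1-yl)-4,6-dimethyl-2,3,7-trioxabicyclo[4.3.0]nonan-8-one F4, which are separated by chromatography. The route is rejoined at 20, at the cost of half the material.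

**Step 4 is the second risk.**
- The β-carbon C3 sits next to a quaternary centre, so the Michael closure may be slow.
- The ester enolate may expel the hemiketal alkoxide to give a C2–C3 epoxide.
- Part of the primary ozonide may cleave the other way, giving the ketone.
- Formaldehyde and small peroxides remain in the pot.

The fallback sets out from 11 and builds the hydroperoxyketal from a carbonyl group instead of a carbonyl oxide. Ozonolysis in CH2Cl2 with Me2S work-up gives methyl (2E,4S)-4-hydroxy-4-methyl-6-oxohexadec-2-en-15-ynoate F5. Perhydration of F5 with urea·H2O2 and catalytic Sc(OTf)3 in MeOH gives 15, where the route is rejoined. Purified 15 is then closed through 16 to 17 with Et2NH in CF3CH2OH, a strongly protic medium that protonates the enolate before it can form the epoxide.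

**Step 7 is the third risk.**
- The borane, free phosphine or zerovalent palladium may attack the O–O bond.
- Aqueous base may open the β-peroxy lactone by retro-Michael reaction.

The fallback sets out from 20 and replaces boron and base by tin under neutral conditions. Hydrostannylation (Bu3SnH, PdCl2(PPh3)2 2 mol %, THF, 0 °C) gives (1S,4S,6S)-4,6-dimethyl-4-[(9E)-10-(tributylstannyl)dec-9-en-1-yl]-2,3,7-trioxabicyclo[4.3.0]nonan-8-one F6, which is freed of its internal regioisomer by chromatography. Stille coupling of F6 with 23 (Pd2(dba)3, AsPh3, N-methylpyrrolidone, rt) rejoins the route at 26.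

## Further compounds

F1 | step 5 | methyl (2E,4S)-4-hydroxy-4,6-dimethyl-6-[(triethylsilyl)peroxy]hexadec-2-en-15-ynoate (C6 epimers) | COC(=O)/C=C/[C@@](C)(O)CC(C)(OO[Si](CC)(CC)CC)CCCCCCCCC#C
F2 | step 5 | methyl (2E,4S)-6-hydroperoxy-4-hydroxy-4,6-dimethylhexadec-2-en-15-ynoate (C6 epimers) | COC(=O)/C=C/[C@@](C)(O)CC(C)(OO)CCCCCCCCC#C
F3 | step 5 | methyl 2-[(3S,4S)-6-(dec-9-yn-1-yl)-4-hydroxy-4,6-dimethyl-1,2-dioxan-3-yl]acetate (C6 epimers) | COC(=O)C[C@@H]1OOC(C)(CCCCCCCCC#C)C[C@]1(C)O
F4 | step 5 | (1S,4R,6S)-4-(dec-9-yn-1-yl)-4,6-dimethyl-2,3,7-trioxabicyclo[4.3.0]nonan-8-one | C#CCCCCCCCC[C@]1(C)C[C@]2(C)OC(=O)C[C@@H]2OO1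
F5 | step 4 | methyl (2E,4S)-4-hydroxy-4-methyl-6-oxohexadec-2-en-15-ynoate | COC(=O)/C=C/[C@@](C)(O)CC(=O)CCCCCCCCC#C
F6 | step 7 | (1S,4S,6S)-4,6-dimethyl-4-[(9E)-10-(tributylstannyl)dec-9-en-1-yl]-2,3,7-trioxabicyclo[4.3.0]nonan-8-one | CCCC[Sn](CCCC)(CCCC)/C=C/CCCCCCCC[C@@]1(C)C[C@]2(C)OC(=O)C[C@@H]2OO1
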